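## The problem

Compound 22 is a 2,5-diaryl-3,4-dimethyltetrahydrofuran with all four ring substituents on one face, (2S,3R,4S,5R): ring A (4-hydroxyphenyl) sits on C2 and ring B on C5. Ring B carries, ortho to its phenol, a (2R)-1-(4-hydroxyphenyl)propan-2-yl chain whose methine Cα bears ring B, a methyl group and the CH2 group (Cβ) that leads to ring C.

The all-cis ring is the least stable diastereomer, and both ring C–O bonds are benzylic to para-oxygenated arenes. Acids can therefore ionise and epimerise it, and a hot phenoxide can open it through a quinone methide, so the three phenols must be unmasked under neutral conditions.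

Inside the ring one centre can control the others: a carbinol centre at C2 directs syn-hydrogenation to C3 and C4, and the three cis substituents then direct hydride to the far face of an oxocarbenium ion at C5. The ring would be meso if rings A and B were alike, so its absolute sense exists only relative to the side chain and must be set by a reagent.

Cα is insulated from the ring by ring B and also needs reagent control. A mismatch gives a diastereomer that will be very hard to remove, so both controls must be high.

The feature that opens the key step is the array Cα(ring B)(CH3)–CβH2–ring C. It is an isopropenyl unit that has gained one aryl group at each carbon, which is what a 1,2-metallate shift on an isopropenyl boron ate complex delivers, with boron left on Cα as a traceless handle.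

## Retrosynthesis

**22 ⇒ 21.** The three phenolic O–benzyl bonds are cut first, leading to tris(benzyl ether) 21. Benzyl is chosen over methyl because demethylation needs either boron halides, which ionise the ring, or hot thiolate, which invites quinone methide opening. Silyl ethers are ruled out on ring B because an ortho-lithiated aryl silyl ether suffers oxygen-to-carbon silyl migration. Compound 21 is simpler only in lacking acidic phenols, which is what allows the organolithium and fluoride chemistry before it. The forward reaction must hydrogenolyse aryl benzyl ethers faster than the benzylic C–O bonds of the ring.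

**21 ⇒ 20.** The Cα–H bond is traced back to a Cα–B bond in tertiary boronic ester 20. Cutting a carbon substituent directly at the C–H stereocentre would call for an enantioselective coupling of a secondary alkyl metal. Boron on Cα instead turns Cα into a migration terminus and lets two bonds form at once. Compound 20 is no smaller than 21, but it is the direct product of a three-component union. The forward reaction must replace boron by hydrogen with retention at a crowded tertiary benzylic carbon.

**20 ⇒ 18 + 17 + 16 (key disconnection).** The ring B–Cα and Cβ–ring C bonds are cut together. This gives aryllithium 18, isopropenylboronic ester 17 and aryl triflate 16. Cutting only one of the two bonds would leave a chiral three-carbon piece to be made separately. Cutting both makes the three-carbon piece an achiral commercial reagent and brings the whole side chain in after the ring is finished. Compound 18 carries no side chain and no Cα, so the ring is made once and joined late. The forward reaction must let the chiral palladium catalyst choose the alkene face, and the 1,2-shift must outrun direct transmetalation.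

**18 ⇒ 14 ⇒ 12 ⇒ 8 + 10.** The C–Li bond of 18 comes from the C–Br bond of 14. In 14 the C5–H bond is cut (hydride to oxocarbenium ion 13, formed from lactol 12), then the C5–ring B bond (Grignard reagent 11, made from 10, adding to lactone 8). Hydrogenating a 2,5-diarylfuran would give the all-cis ring in one step, but only as a racemate; the lactone carries absolute configuration into the ring. The bromine must already sit on ring B, since 14 could not be brominated selectively on one of two similar rings, hence the iodide/bromide pair in 10. The precursors are a three-stereocentre lactone and a flat arene. The forward reactions need mono-addition to the lactone and hydride delivery anti to three cis substituents.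

**8 ⇒ 7 ⇒ 5 ⇒ 4 ⇒ 1 + 2.** The C3–H and C4–H bonds of 8 are cut (syn-hydrogenation of butenolide 7 anti to the aryl group). Then the C5–H bond of 7 is cut (enantioselective reduction of keto ester 5, lactonisation of hydroxy ester 6). Finally the ring A–carbonyl bond is cut (Grignard reagent 3 from 1 adding to anhydride 2, giving pseudo-acid 4, then esterification). Reducing a saturated keto acid instead would follow the Felkin model and give the 4,5-trans lactone, so the alkene is kept until the carbinol centre is in place. This reduces the ring to one stereocentre set by a catalyst and to two commodity materials. The forward reactions need enantioface selection at a ketone flanked by two unsaturated groups and a clean face-selective hydrogenation of a tetrasubstituted alkene.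

**10 ⇒ 9 and 16 ⇒ 15.** One O–C bond and one O–S bond are cut. These are routine O-functionalisations of commercial phenols 9 and 15 and need no selectivity.

## Roads not taken

**Alternative 1: carbene C–H insertion into a 4-methoxybenzyl ether.**
- **Cut:** the Cα–Cβ bond, with the ring-B phenol oxygen temporarily tied to Cβ.
- **Forward key step:** diazo ester A2 and a chiral dirhodium tetracarboxylate such as Rh2(S-PTTL)4 would give a rhodium carbene. This inserts into the benzylic C–H bond of the 4-methoxybenzyl ether and closes the cis-dihydrobenzofuran A1.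
- **Merits:** the reaction type is established for exactly this ring system, it is intramolecular, and the ortho oxygen of ring B serves as the tether. On this point it is better than the chosen plan, where the same oxygen is a steric burden on the migrating carbon.
- **Weak points:** A1 is at the wrong oxidation level. The ester must become a methyl group in about three steps without epimerising C3, which is Cα itself and α to the ester. The C2–O bond must be hydrogenolysed before the tetrahydrofuran is attached, because the ring's benzylic ethers would not survive later. The freed phenol must then be re-protected, and the bromide metalated and joined to lactone chemistry as a precious chiral aryl metal.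
- **Comparison:** the ring synthesis is the same in both plans. The alternative spends roughly six or seven operations on the side chain where the chosen plan spends two after the key step. Against that, the chosen plan has to accept an untested hindered migrating group.

**Alternative 2: donor–acceptor cyclopropane and aldehyde [3+2] annulation.**
- **Cut:** O1–C2 and C4–C5 of the tetrahydrofuran.
- **Forward key step:** Sn(OTf)2 would promote attack of the oxygen of aldehyde A5 on the aryl-bearing carbon of trans-cyclopropane A4 with inversion. The malonate carbon then closes on the carbonyl carbon to give diester A3.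
- **Merits:** a convergent ring construction that transfers the cyclopropane configuration to C2 and sets the 2,5-cis relation in one step. This is better than the stepwise lactone route in bond economy.
- **Weak points:** A3 has two esters on C4 where the target needs one methyl group cis to both neighbours. Dealkoxycarbonylation leaves an epimerisable ester that prefers the trans arrangement, and three more steps turn it into methyl. A5 already contains Cα, so a separate asymmetric synthesis of the side chain is still needed. A4 needs its own enantioselective cyclopropanation, and the mesylate must later be removed from a phenol on the acid-sensitive ring.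
- **Comparison:** the alternative wins on convergence at the ring. The chosen plan wins because its two face-selective hydrogen deliveries give the all-cis array directly and because its key step creates Cα rather than presupposing it.

**Alternative 3: Prins–pinacol ring contraction of an allylic diol acetal.**
- **Cut:** C4–C5 and C2–C3 of the tetrahydrofuran.
- **Forward key step:** SnCl4 would ionise dioxolane A7 to an oxocarbenium ion. The (Z)-propenyl terminus closes a six-membered ring, and a pinacol shift of the ring-A carbon contracts it to the all-cis carbaldehyde A6.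
- **Merits:** two C–C bonds and the ring form in one step, and the all-cis array is the natural outcome of the chair-like cyclisation. Here the alternative is better than the chosen plan, which reaches the same array in three separate stereo-determining steps.
- **Weak points:** the formyl group must become methyl in about three steps, while its carbon, α to the aldehyde, can epimerise to the trans series. SnCl4 is the kind of Lewis acid that opens electron-rich benzylic ethers, so the phenols must be masked as deactivating pivalates. A7 needs an enantiopure diol with a (Z)-propenyl group and an aldehyde that already contains Cα.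
- **Comparison:** the chosen plan uses no Lewis acid stronger than BF3·OEt2 at −78 °C, makes the ring from commodity materials, and introduces Cα in the step that attaches the chain. In return it has the longer ring synthesis.

Key step: step 9

Remark on the chemistry: the sense of induction in the two catalyst-controlled steps (3 and 9) is assigned by analogy with simpler substrates. Both antipodes of each catalyst are available, and the one that gives 7 as the 5R isomer and 20 as the R isomer at Cα is to be used. The MandyPhos ligand meant in step 9 is a 1,1'-bis(diarylphosphino)-2,2'-bis[α-(dimethylamino)benzyl]ferrocene (aryl = 3,5-dimethylphenyl suggested).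

## Route

Step 1
Reactants: 1 1-(benzyloxy)-4-bromobenzene; 2 2,3-dimethylmaleic anhydride
Product: 4 5-[4-(benzyloxy)phenyl]-5-hydroxy-3,4-dimethylfuran-2(5H)-one (racemic pseudo-acid), via 4-(benzyloxy)phenylmagnesium bromide 3 (not isolated)
Conditions: Mg, THF, reflux; then added to 2, THF, −78 °C → 0 °C; aq. HCl
Reagents that add atoms: none
Why: Grignard formation and mono-addition to a cyclic anhydride; the first adduct is a magnesium carboxylate/lactol alkoxide that resists a second addition at low temperature, and acidification gives the ring tautomer.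

Step 2
Reactants: 4 5-[4-(benzyloxy)phenyl]-5-hydroxy-3,4-dimethylfuran-2(5H)-one
Product: 5 methyl (2Z)-4-[4-(benzyloxy)phenyl]-2,3-dimethyl-4-oxobut-2-enoate
Conditions: MeI, K2CO3, DMF, rt
Reagents that add atoms: iodomethane, CI
Why: Base opens the pseudo-acid to the keto carboxylate, and O-alkylation of the carboxylate gives the open-chain ester with the free aryl ketone; the Z geometry is inherited from the anhydride.

Step 3
Reactants: 5 methyl (2Z)-4-[4-(benzyloxy)phenyl]-2,3-dimethyl-4-oxobut-2-enoate
Product: 7 (5R)-5-[4-(benzyloxy)phenyl]-3,4-dimethylfuran-2(5H)-one, via methyl (2Z,4R)-4-[4-(benzyloxy)phenyl]-4-hydroxy-2,3-dimethylbut-2-enoate 6 (not isolated)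
Conditions: RuCl[(S,S)-TsDPEN](p-cymene) or its oxo-tethered analogue RuCl[(S,S)-Ts-DENEB] (1 mol%), HCO2H/Et3N (5:2), 40 °C; dilute acid work-up
Reagents that add atoms: none
Why: Noyori–Ikariya asymmetric transfer hydrogenation with lactonisation in the same flask, as known for 2-acylbenzoates giving phthalides and for ortho-substituted benzophenones; the catalyst should tell the coplanar 4-benzyloxyphenyl group from the twisted, fully substituted alkenyl group and so set C5, and hydroxy ester 6 closes at once in the acidic medium, which also leaves the γ-proton of 7 untouched.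

Step 4
Reactants: 7 (5R)-5-[4-(benzyloxy)phenyl]-3,4-dimethylfuran-2(5H)-one
Product: 8 (3S,4R,5S)-5-[4-(benzyloxy)phenyl]-3,4-dimethyloxolan-2-one (all-cis lactone)
Conditions: H2 (4 atm), 5% Rh/Al2O3, EtOAc, rt
Reagents that add atoms: none
Why: Heterogeneous syn-hydrogenation of the butenolide alkene from the face opposite the C5 aryl group puts both methyl groups cis to it (C5 is unchanged in space; its descriptor changes only through the priority rules); rhodium on alumina spares benzyl ethers and the benzylic lactone C–O bond better than palladium.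

Step 5
Reactants: 9 2-bromo-4-iodophenol
Product: 10 1-(benzyloxy)-2-bromo-4-iodobenzene
Conditions: BnBr, K2CO3, acetone, reflux
Reagents that add atoms: benzyl bromide, BrCc1ccccc1
Why: Williamson ether synthesis on a phenol.

Step 6
Reactants: 8 (3S,4R,5S)-5-[4-(benzyloxy)phenyl]-3,4-dimethyloxolan-2-one; 10 1-(benzyloxy)-2-bromo-4-iodobenzene
Product: 12 (3S,4R,5S)-2-[4-(benzyloxy)-3-bromophenyl]-5-[4-(benzyloxy)phenyl]-3,4-dimethyloxolan-2-ol (lactol, either configuration at C2, in equilibrium with the open hydroxy ketone), via [4-(benzyloxy)-3-bromophenyl]magnesium chloride 11 (not isolated)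
Conditions: 10, iPrMgCl·LiCl (1.05 equiv), THF, −15 °C; then 8, −15 → 0 °C; aq. NH4Cl
Reagents that add atoms: none
Why: Iodine–magnesium exchange is much faster at iodide than at bromide, and addition of an aryl Grignard reagent to a γ-lactone stops at the magnesium hemiketal alkoxide at low temperature, as in C-aryl glycoside syntheses.

Step 7
Reactants: 12 (3S,4R,5S)-2-[4-(benzyloxy)-3-bromophenyl]-5-[4-(benzyloxy)phenyl]-3,4-dimethyloxolan-2-ol
Product: 14 (2S,3R,4S,5R)-2-[4-(benzyloxy)phenyl]-5-[4-(benzyloxy)-3-bromophenyl]-3,4-dimethyloxolane (all-cis), via cyclic oxocarbenium ion 13 (not isolated)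
Conditions: Et3SiH (3 equiv), BF3·OEt2 (2 equiv), CH2Cl2, −78 °C
Reagents that add atoms: none
Why: Ionic hydrogenation of a lactol: BF3 ionises 12 to the aryl-stabilised oxocarbenium ion 13, and the silane delivers hydride to the face opposite the two methyl groups and ring A, so ring B ends cis to all three; the low temperature suppresses proton loss to the enol ether and ionisation of the other benzylic C–O bond.

Step 8
Reactants: 15 4-(benzyloxy)phenol
Product: 16 4-(benzyloxy)phenyl trifluoromethanesulfonate
Conditions: Tf2O, pyridine, CH2Cl2, 0 °C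
Reagents that add atoms: trifluoromethanesulfonic anhydride, O=S(=O)(OS(=O)(=O)C(F)(F)F)C(F)(F)F
Why: Standard O-sulfonylation of a phenol.

Step 9
Reactants: 14 (2S,3R,4S,5R)-2-[4-(benzyloxy)phenyl]-5-[4-(benzyloxy)-3-bromophenyl]-3,4-dimethyloxolane; 16 4-(benzyloxy)phenyl trifluoromethanesulfonate; 17 isopropenylboronic acid pinacol ester
Product: 20 (2S,3R,4S,5R)-2-[4-(benzyloxy)phenyl]-5-{4-(benzyloxy)-3-[(2R)-1-[4-(benzyloxy)phenyl]-2-(4,4,5,5-tetramethyl-1,3,2-dioxaborolan-2-yl)propan-2-yl]phenyl}-3,4-dimethyloxolane, via aryllithium 18 (not isolated), via lithium boron ate complex 19 (not isolated)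
Conditions: t-BuLi (2 equiv), Et2O, −78 °C; 17, −78 °C → rt; solvent changed to THF; KOTf (2 equiv), Pd(OAc)2 (3 mol%), MandyPhos ligand (3.6 mol%), 16, 60 °C
Reagents that add atoms: none
Why: Bromine–lithium exchange gives 18, which adds to boron of 17 to form ate complex 19. Oxidative addition of 16 to zerovalent palladium (formed from Pd(OAc)2 and the diphosphine) gives a cationic aryl–palladium species that binds the isopropenyl π bond of 19. Ring B then shifts from boron to Cα anti to palladium while palladium bonds to Cβ, and reductive elimination joins Cβ to ring C and returns zerovalent palladium. The closest known reaction type is the palladium/MandyPhos conjunctive cross-coupling of α-substituted alkenyl boron ate complexes with aryl triflates, which gives tertiary boronic esters and accepts aryl migrating groups. No ring is closed. The one new stereocentre, Cα, is set by the chiral diphosphine through the alkene face to which palladium binds; the ring stereocentres are too remote to interfere, so the ligand antipode decides the outcome. The step needs the conjunctive pathway to outrun direct transmetalation of the isopropenyl or aryl group; the chelating ligand, the cationic palladium (triflate counter-ion, KOTf to take up the bromide formed in the exchange) and the high migratory aptitude of an electron-rich aryl group secure this. The ortho benzyloxy group is the untested element, since it crowds the migrating carbon.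

Step 10
Reactants: 20 tertiary boronic ester as named in step 9
Product: 21 (2S,3R,4S,5R)-2-[4-(benzyloxy)phenyl]-5-{4-(benzyloxy)-3-[(2R)-1-[4-(benzyloxy)phenyl]propan-2-yl]phenyl}-3,4-dimethyloxolane
Conditions: TBAF·3H2O (3 equiv), n-pentane with the minimum of toluene, 45 °C
Reagents that add atoms: none
Why: Fluoride-promoted protodeboronation of a tertiary benzylic (aryl dialkyl) boronic ester; the fluoride ate complex is protonated on the face that bears boron by the water it carries, so boron is replaced by hydrogen with retention and Cα becomes R.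

Step 11
Reactants: 21 tris(benzyl ether) as named in step 10
Product: 22 4-[(2S,3R,4S,5R)-5-{4-hydroxy-3-[(2R)-1-(4-hydroxyphenyl)propan-2-yl]phenyl}-3,4-dimethyloxolan-2-yl]phenol (target)
Conditions: H2 (1 atm), 10% Pd/C, EtOAc/EtOH, rt, stopped after uptake of 3 equiv
Reagents that add atoms: none
Why: Hydrogenolysis of aryl benzyl ethers under neutral conditions; these cleave faster than the secondary benzylic C–O bonds of the ring, as in syntheses of phenolic 2,5-diaryltetrahydrofuran lignans, and no acid or base reaches the all-cis ring.

## Compound list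

1 | 1-(benzyloxy)-4-bromobenzene | Brc1ccc(OCc2ccccc2)cc1 | starting material
2 | 2,3-dimethylmaleic anhydride | CC1=C(C)C(=O)OC1=O | starting material
3 | 4-(benzyloxy)phenylmagnesium bromide | Br[Mg]c1ccc(OCc2ccccc2)cc1 | intermediate (not isolated)
4 | 5-[4-(benzyloxy)phenyl]-5-hydroxy-3,4-dimethylfuran-2(5H)-one, racemic | CC1=C(C)C(O)(c2ccc(OCc3ccccc3)cc2)OC1=O | intermediate
5 | methyl (2Z)-4-[4-(benzyloxy)phenyl]-2,3-dimethyl-4-oxobut-2-enoate | COC(=O)/C(C)=C(/C)C(=O)c1ccc(OCc2ccccc2)cc1 | intermediate
6 | methyl (2Z,4R)-4-[4-(benzyloxy)phenyl]-4-hydroxy-2,3-dimethylbut-2-enoate | COC(=O)/C(C)=C(/C)[C@H](O)c1ccc(OCc2ccccc2)cc1 | intermediate (not isolated)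
7 | (5R)-5-[4-(benzyloxy)phenyl]-3,4-dimethylfuran-2(5H)-one | CC1=C(C)C(=O)O[C@@H]1c1ccc(OCc2ccccc2)cc1 | intermediate
8 | (3S,4R,5S)-5-[4-(benzyloxy)phenyl]-3,4-dimethyloxolan-2-one | C[C@@H]1[C@H](C)C(=O)O[C@@H]1c1ccc(OCc2ccccc2)cc1 | intermediate
9 | 2-bromo-4-iodophenol | Oc1ccc(I)cc1Br | starting material
10 | 1-(benzyloxy)-2-bromo-4-iodobenzene | Brc1cc(I)ccc1OCc1ccccc1 | intermediate
11 | [4-(benzyloxy)-3-bromophenyl]magnesium chloride (LiCl complex) | Cl[Mg]c1ccc(OCc2ccccc2)c(Br)c1 | intermediate (not isolated)
12 | (3S,4R,5S)-2-[4-(benzyloxy)-3-bromophenyl]-5-[4-(benzyloxy)phenyl]-3,4-dimethyloxolan-2-ol (C2 undefined) | C[C@@H]1[C@H](C)C(O)(c2ccc(OCc3ccccc3)c(Br)c2)O[C@@H]1c1ccc(OCc2ccccc2)cc1 | intermediate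
13 | (3S,4R,5S)-2-[4-(benzyloxy)-3-bromophenyl]-5-[4-(benzyloxy)phenyl]-3,4-dimethyl-4,5-dihydro-3H-furan-1-ium | C[C@@H]1[C@H](C)C(c2ccc(OCc3ccccc3)c(Br)c2)=[O+][C@@H]1c1ccc(OCc2ccccc2)cc1 | intermediate (not isolated)
14 | (2S,3R,4S,5R)-2-[4-(benzyloxy)phenyl]-5-[4-(benzyloxy)-3-bromophenyl]-3,4-dimethyloxolane | C[C@@H]1[C@H](C)[C@H](c2ccc(OCc3ccccc3)c(Br)c2)O[C@@H]1c1ccc(OCc2ccccc2)cc1 | intermediate
15 | 4-(benzyloxy)phenol | Oc1ccc(OCc2ccccc2)cc1 | starting material
16 | 4-(benzyloxy)phenyl trifluoromethanesulfonate | O=S(=O)(Oc1ccc(OCc2ccccc2)cc1)C(F)(F)F | intermediate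
17 | isopropenylboronic acid pinacol ester | CC(=C)B1OC(C)(C)C(C)(C)O1 | starting material
18 | {2-(benzyloxy)-5-[(2R,3S,4R,5S)-5-[4-(benzyloxy)phenyl]-3,4-dimethyloxolan-2-yl]phenyl}lithium | C[C@@H]1[C@H](C)[C@H](c2ccc(OCc3ccccc3)c([Li])c2)O[C@@H]1c1ccc(OCc2ccccc2)cc1 | intermediate (not isolated)
19 | lithium ate complex of 18 and 17 (boron bears the aryl group of 18, isopropenyl and pinacolato) | [Li+].C[C@@H]1[C@H](C)[C@H](c2ccc(OCc3ccccc3)c([B-]3(C(C)=C)OC(C)(C)C(C)(C)O3)c2)O[C@@H]1c1ccc(OCc2ccccc2)cc1 | intermediate (not isolated)
20 | (2S,3R,4S,5R)-2-[4-(benzyloxy)phenyl]-5-{4-(benzyloxy)-3-[(2R)-1-[4-(benzyloxy)phenyl]-2-(4,4,5,5-tetramethyl-1,3,2-dioxaborolan-2-yl)propan-2-yl]phenyl}-3,4-dimethyloxolane | C[C@@H]1[C@H](C)[C@H](c2ccc(OCc3ccccc3)c([C@](B3OC(C)(C)C(C)(C)O3)(C)Cc3ccc(OCc4ccccc4)cc3)c2)O[C@@H]1c1ccc(OCc2ccccc2)cc1 | intermediate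
21 | (2S,3R,4S,5R)-2-[4-(benzyloxy)phenyl]-5-{4-(benzyloxy)-3-[(2R)-1-[4-(benzyloxy)phenyl]propan-2-yl]phenyl}-3,4-dimethyloxolane | C[C@@H]1[C@H](C)[C@H](c2ccc(OCc3ccccc3)c([C@H](C)Cc3ccc(OCc4ccccc4)cc3)c2)O[C@@H]1c1ccc(OCc2ccccc2)cc1 | intermediate
22 | 4-[(2S,3R,4S,5R)-5-{4-hydroxy-3-[(2R)-1-(4-hydroxyphenyl)propan-2-yl]phenyl}-3,4-dimethyloxolan-2-yl]phenol | C[C@@H]1[C@H](C)[C@H](c2ccc(O)c([C@H](C)Cc3ccc(O)cc3)c2)O[C@@H]1c1ccc(O)cc1 | target

## Step count and least certain steps

Total step count: 11. Longest linear sequence: 9 steps (1, 2, 3, 4, 6, 7, 9, 10, 11).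

**Step 9 (key step).** The 1,2-shift of an ortho-alkoxy aryl group onto a carbon that becomes quaternary may be slow. Direct transmetalation of the ate complex would then give Suzuki-type products, bromide from the exchange could block the cationic palladium, or face selection could be poor.

The fallback sets out from 14 and rejoins the route at 21:
- Suzuki–Miyaura coupling of 14 with 17 (Pd(dppf)Cl2, K3PO4, dioxane/water) would give the α-methylstyrene (2S,3R,4S,5R)-2-[4-(benzyloxy)phenyl]-5-[4-(benzyloxy)-3-(prop-1-en-2-yl)phenyl]-3,4-dimethyloxolane F1.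
- Enantioselective hydroboration of this 1,1-disubstituted alkene with pinacolborane (CoCl2 complex of a chiral iminopyridine–oxazoline ligand, activated with NaBHEt3) would give the primary boronic ester (2S,3R,4S,5R)-2-[4-(benzyloxy)phenyl]-5-{4-(benzyloxy)-3-[(2R)-1-(4,4,5,5-tetramethyl-1,3,2-dioxaborolan-2-yl)propan-2-yl]phenyl}-3,4-dimethyloxolane F2, with Cα already set.
- B-alkyl Suzuki–Miyaura coupling of F2 with 1 (Pd(OAc)2, RuPhos, K3PO4, toluene/water) would give 21.

**Step 3.** Discrimination between the aryl and the alkenyl substituent of the ketone may be insufficient or of the wrong sense, and the hindered ketone may react slowly.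

The fallback sets out from 4 and rejoins at 8:
- NaBH4 in aqueous NaOH, then acidification, would give racemic 5-[4-(benzyloxy)phenyl]-3,4-dimethylfuran-2(5H)-one F3.
- Hydrogenation as in step 4 would give the racemic all-cis lactone rac-(3S,4R,5S)-5-[4-(benzyloxy)phenyl]-3,4-dimethyloxolan-2-one F4.
- The enantiomers would be separated by preparative chromatography on a chiral stationary phase to give 8, with the absolute configuration assigned later on bromide 14.

**Step 4.** Hydrogenolysis of the benzylic lactone C–O bond or of the benzyl ether, saturation of an arene, or incomplete reduction of the tetrasubstituted alkene may compete.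

The fallback delivers hydride and proton separately, sets out from 7 and rejoins at 8:
- Conjugate reduction with NiCl2·6H2O/NaBH4 (MeOH/THF, −20 °C) would set C4 anti to the aryl group and give (4R,5S)-5-[4-(benzyloxy)phenyl]-3,4-dimethyloxolan-2-one as a mixture of C3 epimers F5.
- LiN(SiMe3)2 (THF, −78 °C) would give the lithium enolate of this lactone F6.
- Kinetic protonation with 2,6-di-tert-butyl-4-methylphenol from the face opposite the C4 methyl group would give 8.

**Step 7.** The oxocarbenium ion may lose a proton from the adjacent methyl-bearing carbon and be reprotonated, or the other benzylic C–O bond may ionise. Either process erodes the all-cis array toward more stable isomers.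

The fallback sets out from 12 and rejoins at 14:
- Dehydration (MsCl, Et3N, CH2Cl2, 0 °C) would give the enol ether (2S,3R)-2-[4-(benzyloxy)phenyl]-5-[4-(benzyloxy)-3-bromophenyl]-3,4-dimethyl-2,3-dihydrofuran F7.
- Hydrogenation over Pt/C in EtOAc from the face opposite ring A and the C3 methyl group would set both remaining centres by syn addition. Any earlier epimerisation next to the lactol carbon would then be erased.

**Step 10.** Fluoride may add slowly to the crowded tertiary boron, or configuration may be partly lost through a carbanion-like pathway at the benzylic carbon.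

The fallback avoids a tertiary boronate while keeping the conjunctive coupling. It sets out from 14 and rejoins at 21:
- Under the conditions of step 9, but with vinylboronic acid pinacol ester in place of 17, 14 and 16 would give the secondary benzylic boronic ester (2S,3R,4S,5R)-2-[4-(benzyloxy)phenyl]-5-{4-(benzyloxy)-3-[(1R)-2-[4-(benzyloxy)phenyl]-1-(4,4,5,5-tetramethyl-1,3,2-dioxaborolan-2-yl)ethyl]phenyl}-3,4-dimethyloxolane F8.
- Matteson homologation (BrCH2Cl, n-BuLi, THF, −78 °C → rt), which proceeds with retention, would give the primary boronic ester (2S,3R,4S,5R)-2-[4-(benzyloxy)phenyl]-5-{4-(benzyloxy)-3-[(2R)-1-[4-(benzyloxy)phenyl]-3-(4,4,5,5-tetramethyl-1,3,2-dioxaborolan-2-yl)propan-2-yl]phenyl}-3,4-dimethyloxolane F9.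
- Radical protodeboronation of its phenyllithium ate complex (thiophenol, [Ir(dF(CF3)ppy)2(dtbbpy)]PF6, blue light) would turn the CH2–B group into the methyl group of 21 without touching Cα.

## Further compounds

F1 | step 9 | (2S,3R,4S,5R)-2-[4-(benzyloxy)phenyl]-5-[4-(benzyloxy)-3-(prop-1-en-2-yl)phenyl]-3,4-dimethyloxolane | C[C@@H]1[C@H](C)[C@H](c2ccc(OCc3ccccc3)c(C(C)=C)c2)O[C@@H]1c1ccc(OCc2ccccc2)cc1
F2 | step 9 | (2S,3R,4S,5R)-2-[4-(benzyloxy)phenyl]-5-{4-(benzyloxy)-3-[(2R)-1-(4,4,5,5-tetramethyl-1,3,2-dioxaborolan-2-yl)propan-2-yl]phenyl}-3,4-dimethyloxolane | C[C@@H]1[C@H](C)[C@H](c2ccc(OCc3ccccc3)c([C@H](C)CB3OC(C)(C)C(C)(C)O3)c2)O[C@@H]1c1ccc(OCc2ccccc2)cc1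
F3 | step 3 | racemic 5-[4-(benzyloxy)phenyl]-3,4-dimethylfuran-2(5H)-one | CC1=C(C)C(=O)OC1c1ccc(OCc2ccccc2)cc1
F4 | step 3 | rac-(3S,4R,5S)-5-[4-(benzyloxy)phenyl]-3,4-dimethyloxolan-2-one (both enantiomers of the all-cis lactone) | C[C@@H]1[C@H](C)C(=O)O[C@@H]1c1ccc(OCc2ccccc2)cc1.C[C@H]1[C@@H](C)C(=O)O[C@H]1c1ccc(OCc2ccccc2)cc1
F5 | step 4 | (4R,5S)-5-[4-(benzyloxy)phenyl]-3,4-dimethyloxolan-2-one, mixture of C3 epimers | C[C@@H]1C(C)C(=O)O[C@@H]1c1ccc(OCc2ccccc2)cc1
F6 | step 4 | lithium enolate of (4R,5S)-5-[4-(benzyloxy)phenyl]-3,4-dimethyloxolan-2-one | [Li+].C[C@@H]1C(C)=C([O-])O[C@@H]1c1ccc(OCc2ccccc2)cc1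
F7 | step 7 | (2S,3R)-2-[4-(benzyloxy)phenyl]-5-[4-(benzyloxy)-3-bromophenyl]-3,4-dimethyl-2,3-dihydrofuran | C[C@@H]1C(C)=C(c2ccc(OCc3ccccc3)c(Br)c2)O[C@@H]1c1ccc(OCc2ccccc2)cc1
F8 | step 10 | (2S,3R,4S,5R)-2-[4-(benzyloxy)phenyl]-5-{4-(benzyloxy)-3-[(1R)-2-[4-(benzyloxy)phenyl]-1-(4,4,5,5-tetramethyl-1,3,2-dioxaborolan-2-yl)ethyl]phenyl}-3,4-dimethyloxolane | C[C@@H]1[C@H](C)[C@H](c2ccc(OCc3ccccc3)c([C@H](B3OC(C)(C)C(C)(C)O3)Cc3ccc(OCc4ccccc4)cc3)c2)O[C@@H]1c1ccc(OCc2ccccc2)cc1
F9 | step 10 | (2S,3R,4S,5R)-2-[4-(benzyloxy)phenyl]-5-{4-(benzyloxy)-3-[(2R)-1-[4-(benzyloxy)phenyl]-3-(4,4,5,5-tetramethyl-1,3,2-dioxaborolan-2-yl)propan-2-yl]phenyl}-3,4-dimethyloxolane | C[C@@H]1[C@H](C)[C@H](c2ccc(OCc3ccccc3)c([C@H](CB3OC(C)(C)C(C)(C)O3)Cc3ccc(OCc4ccccc4)cc3)c2)O[C@@H]1c1ccc(OCc2ccccc2)cc1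
A1 | alternative 1 | methyl (2R,3S)-5-bromo-2-(4-methoxyphenyl)-2,3-dihydro-1-benzofuran-3-carboxylate (cis) | COC(=O)[C@H]1c2cc(Br)ccc2O[C@H]1c1ccc(OC)cc1
A2 | alternative 1 | methyl 2-{5-bromo-2-[(4-methoxyphenyl)methoxy]phenyl}-2-diazoacetate | COC(=O)C(=[N+]=[N-])c1cc(Br)ccc1OCc1ccc(OC)cc1
A3 | alternative 2 | dimethyl 2,3-cis-2,5-cis-2-[4-(methanesulfonyloxy)phenyl]-5-{4-methoxy-3-[(2R)-1-(4-methoxyphenyl)propan-2-yl]phenyl}-3-methyloxolane-4,4-dicarboxylate | C[C@@H]1C(C(=O)OC)(C(=O)OC)[C@H](c2ccc(OC)c([C@H](C)Cc3ccc(OC)cc3)c2)O[C@@H]1c1ccc(OS(C)(=O)=O)cc1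
A4 | alternative 2 | dimethyl (2R,3S)-2-[4-(methanesulfonyloxy)phenyl]-3-methylcyclopropane-1,1-dicarboxylate (trans) | C[C@@H]1C(C(=O)OC)(C(=O)OC)[C@H]1c1ccc(OS(C)(=O)=O)cc1
A5 | alternative 2 | 4-methoxy-3-[(2R)-1-(4-methoxyphenyl)propan-2-yl]benzaldehyde | O=Cc1ccc(OC)c([C@H](C)Cc2ccc(OC)cc2)c1
A6 | alternative 3 | all-cis 2-(ring A)-5-(ring B)-4-methyloxolane-3-carbaldehyde with the three phenols as pivalates, configuration as in 22 | O=C[C@@H]1[C@H](C)[C@H](c2ccc(OC(=O)C(C)(C)C)c([C@H](C)Cc3ccc(OC(=O)C(C)(C)C)cc3)c2)O[C@@H]1c1ccc(OC(=O)C(C)(C)C)cc1
A7 | alternative 3 | 2-(ring B aryl)-4-(ring A aryl)-5-[(Z)-prop-1-enyl]-1,3-dioxolane with the three phenols as pivalates (ring-A carbon and Cα defined, C2 and C5 of the dioxolane undefined) | C/C=C\C1OC(c2ccc(OC(=O)C(C)(C)C)c([C@H](C)Cc3ccc(OC(=O)C(C)(C)C)cc3)c2)O[C@@H]1c1ccc(OC(=O)C(C)(C)C)cc1
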